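The cyclohexane ring of the target has its arm-bearing carbon C1 flanked by C2 (the methyl carbinol) and C6 (the gem-dimethyl carbon), so both neighbours carry a methyl group. Reading one C6 methyl as a masked cyclopropane CH2 traces the ring back to the achiral, mirror-symmetric diene (2,6-dimethylcyclohexa-2,5-dien-1-yl)methanol, made by Birch reduction of 2,6-dimethylbenzoic acid. One hydroxyl-directed Simmons–Smith reaction under a chiral tartramide boronate then has to choose one of the two enantiotopic C=C bonds, form C6–CH2 and C5–CH2, and fix C1 in absolute terms. Anti epoxidation with hydride opening sets C2, hydrogenolysis unveils the gem-dimethyl group, and a Negishi coupling joins the arm to position 6 of ring A of benzyl-protected luteolin.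

Key step: step 3

Remark on the chemistry: the sense of induction of the tartramide boronate on this homoallylic dienyl carbinol cannot be read from allylic cases; the route is written with the (4R,5R) ligand (from L-tartaric acid), and the (4S,5S) antipode would be taken if the other alkene proved to be favoured.

Locants: C1–C6 in the Why lines are those of the cyclohexane ring of 21 (C1 carries the arm, C2 the hydroxyl, C6 the gem-dimethyl pair, C5 is next to C6). Chromone positions are marked as flavone positions.

Step 1
Reactants: 1 2,6-dimethylbenzoic acid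
Product: 2 2,6-dimethylcyclohexa-2,5-diene-1-carboxylic acid
Conditions: Li, NH3(l)/THF, −78 °C; then NH4Cl
Reagents that add atoms: none
Why: Birch reduction, in which electron transfer to the benzoate gives a carboxylate-stabilised anion that is protonated at C4 by ammonia and at C1 on quench, so the 1,4-dihydro acid with both methyl-bearing carbons still sp2 should form, and it is achiral (mirror plane through C1 and C4).

Step 2
Reactants: 2 2,6-dimethylcyclohexa-2,5-diene-1-carboxylic acid
Product: 3 (2,6-dimethylcyclohexa-2,5-dien-1-yl)methanol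
Conditions: LiAlH4, THF, 0 °C to rt (crude 2 used at once, under argon)
Reagents that add atoms: none
Why: LiAlH4 reduction of a carboxylic acid to the primary alcohol, which leaves the unconjugated diene untouched; immediate use of 2 under argon avoids air re-aromatisation.

Step 3
Reactants: 3 (2,6-dimethylcyclohexa-2,5-dien-1-yl)methanol; 4 diiodomethane
Product: 6 [(1S,2R,6R)-1,3-dimethylbicyclo[4.1.0]hept-3-en-2-yl]methanol, via iodomethylzinc alkoxide 5 (not isolated)
Conditions: Zn(CH2I)2·DME (1.5 equiv, from Et2Zn and CH2I2, CH2Cl2, −10 °C), (4R,5R)-2-butyl-N,N,N′,N′-tetramethyl-1,3,2-dioxaborolane-4,5-dicarboxamide (1.2 equiv), CH2Cl2, −10 °C to rt, quenched when 3 is consumed; aq. NaOH work-up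
Reagents that add atoms: diiodomethane (4), ICI
Why: Proposed new method: the hydroxyl of 3 is zincated to the iodomethylzinc alkoxide 5, which binds to boron of the dioxaborolane while the amide carbonyls hold a second Zn(CH2I)2, and CH2 is then passed to one C=C bond through the concerted butterfly transition state of a Simmons–Smith reaction; the closest known reactions are the dioxaborolane-mediated enantioselective cyclopropanation of allylic alcohols and the hydroxyl-directed cyclopropanation of cyclohexadienyl carbinols, and the reagent-controlled choice between two homoallylic alkenes is the untested part. The cyclopropane closes by a one-step [2+1] syn addition of the carbenoid carbon across C5=C6, both C–C bonds forming together without a radical or ionic intermediate. C5 and C6 are set by delivery from the oxygen on C1, which sits above one face of the almost planar diene, so the CH2 should end up cis to the arm; C1 becomes stereogenic only through the choice of alkene, which the C2-symmetric tartramide has to make. The step needs group selectivity and mono-addition: the first rests on the ligand, the second on a limited amount of carbenoid, and any second cyclopropanation should consume the minor enantiomer of 6 faster and so raise the enantiomeric purity. The methyl groups on C2 and C6 make both alkenes trisubstituted and nucleophilic, which suits the electrophilic zinc carbenoid at low temperature.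

Step 4
Reactants: 6 [(1S,2R,6R)-1,3-dimethylbicyclo[4.1.0]hept-3-en-2-yl]methanol
Product: 7 tert-butyl{[(1S,2R,6R)-1,3-dimethylbicyclo[4.1.0]hept-3-en-2-yl]methoxy}dimethylsilane
Conditions: TBSCl, imidazole, DMF, rt
Reagents that add atoms: tert-butyldimethylsilyl chloride, CC(C)(C)[Si](C)(C)Cl
Why: Imidazole-promoted silylation of a primary alcohol, which removes the hydrogen-bond donor that could steer a peracid to the wrong face and enlarges the arm before the epoxidation.

Step 5
Reactants: 7 tert-butyl{[(1S,2R,6R)-1,3-dimethylbicyclo[4.1.0]hept-3-en-2-yl]methoxy}dimethylsilane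
Product: 8 anti-epoxide of 7 (oxirane on the C2–C3 bond, oxygen on the face opposite to the cyclopropane CH2 and the CH2OTBS arm)
Conditions: mCPBA, NaHCO3, CH2Cl2, 0 °C
Reagents that add atoms: 3-chloroperbenzoic acid, OOC(=O)c1cccc(Cl)c1
Why: Prilezhaev epoxidation, in which the peracid should add to the trisubstituted C2=C3 bond of the flattened ring from the face opposite to the pseudoaxial CH2OTBS arm on C1 and the cyclopropane CH2 (the bias that also governs 3-carene), so both new C–O bonds at C2 and C3 are trans to the arm.

Step 6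
Reactants: 8 anti-epoxide of 7
Product: 9 (1S,2R,3S,6R)-2-{[(tert-butyldimethylsilyl)oxy]methyl}-1,3-dimethylbicyclo[4.1.0]heptan-3-ol
Conditions: LiEt3BH, THF, 0 °C to rt
Reagents that add atoms: none
Why: SN2 hydride opening of a trisubstituted epoxide by LiEt3BH at the less substituted carbon C3, which leaves the C2–O bond intact and so gives the tertiary alcohol at C2 with its oxygen trans to the arm; the silyl ether and the cyclopropane do not react.

Step 7
Reactants: 9 (1S,2R,3S,6R)-2-{[(tert-butyldimethylsilyl)oxy]methyl}-1,3-dimethylbicyclo[4.1.0]heptan-3-ol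
Product: 10 (1S,2R)-2-{[(tert-butyldimethylsilyl)oxy]methyl}-1,3,3-trimethylcyclohexan-1-ol
Conditions: H2 (3 atm), PtO2, AcOH, rt
Reagents that add atoms: none
Why: Catalytic hydrogenolysis of a cyclopropane over PtO2 in acetic acid should cleave the least hindered bond, C5–CH2, between the two less substituted ring carbons, so the CH2 stays on C6 as the second methyl; C6 stops being stereogenic and C1 and C2 are untouched.

Step 8
Reactants: 10 (1S,2R)-2-{[(tert-butyldimethylsilyl)oxy]methyl}-1,3,3-trimethylcyclohexan-1-ol
Product: 11 (1S,2R)-2-(hydroxymethyl)-1,3,3-trimethylcyclohexan-1-ol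
Conditions: TBAF, THF, rt
Reagents that add atoms: none
Why: Fluoride-induced desilylation, driven by the strong Si–F bond, frees the primary alcohol without touching the tertiary alcohol or either stereocenter.

Step 9
Reactants: 11 (1S,2R)-2-(hydroxymethyl)-1,3,3-trimethylcyclohexan-1-ol
Product: 12 (1S,2S)-2-(iodomethyl)-1,3,3-trimethylcyclohexan-1-ol
Conditions: I2, PPh3, imidazole, toluene, 60 °C
Reagents that add atoms: iodine, II
Why: Appel-type iodination, in which only the primary hydroxyl forms the alkoxyphosphonium ion that iodide displaces by SN2 at the CH2 group, so neither stereocenter is involved and the hindered tertiary hydroxyl stays (the descriptor at C1 changes by priority only).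

Step 10
Reactants: 12 (1S,2S)-2-(iodomethyl)-1,3,3-trimethylcyclohexan-1-ol
Product: 13 {[(1S,2S)-2-(iodomethyl)-1,3,3-trimethylcyclohexyl]oxy}trimethylsilane
Conditions: TMSOTf, 2,6-lutidine, CH2Cl2, −78 to 0 °C
Reagents that add atoms: trimethylsilyl trifluoromethanesulfonate, C[Si](C)(C)OS(=O)(=O)C(F)(F)F
Why: Silylation of the tertiary alcohol with a silyl triflate and a hindered pyridine base masks the only acidic proton before the organozinc is made, and the primary iodide is inert under these conditions.

Step 11
Reactants: 14 luteolin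
Product: 15 7-(benzyloxy)-2-[3,4-bis(benzyloxy)phenyl]-5-hydroxy-4H-chromen-4-one
Conditions: BnBr (3.1 equiv), K2CO3, DMF, rt
Reagents that add atoms: benzyl bromide, BrCc1ccccc1
Why: Williamson etherification, in which the 5-hydroxyl is held in a hydrogen bond to the C4 carbonyl and is the least reactive phenol, so three equivalents of benzyl bromide should alkylate O7, O3′ and O4′ only.

Step 12
Reactants: 15 7-(benzyloxy)-2-[3,4-bis(benzyloxy)phenyl]-5-hydroxy-4H-chromen-4-one
Product: 16 7-(benzyloxy)-2-[3,4-bis(benzyloxy)phenyl]-5-hydroxy-6-iodo-4H-chromen-4-one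
Conditions: BnMe3N+ ICl2− (1.05 equiv), CaCO3, CH2Cl2/MeOH, rt
Reagents that add atoms: benzyltrimethylammonium dichloroiodate, C[N+](C)(C)Cc1ccccc1.Cl[I-]Cl
Why: Electrophilic aromatic iodination of the phloroglucinol-type ring A, where the free 5-hydroxyl should direct the mild dichloroiodate reagent to its ortho position, flavone C-6 (the pattern known for 5-hydroxy-7-alkoxyflavones, whereas 5-O-alkyl flavones react at C-8), while ring B, deactivated by the chromone, should not compete with one equivalent.

Step 13
Reactants: 16 7-(benzyloxy)-2-[3,4-bis(benzyloxy)phenyl]-5-hydroxy-6-iodo-4H-chromen-4-one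
Product: 17 5,7-bis(benzyloxy)-2-[3,4-bis(benzyloxy)phenyl]-6-iodo-4H-chromen-4-one
Conditions: BnBr, K2CO3, DMF, 60 °C
Reagents that add atoms: benzyl bromide, BrCc1ccccc1
Why: Williamson etherification under more forcing conditions overcomes the chelation of the 5-hydroxyl and removes the last acidic proton, so that all four phenol ethers can fall in one final hydrogenolysis.

Step 14
Reactants: 13 {[(1S,2S)-2-(iodomethyl)-1,3,3-trimethylcyclohexyl]oxy}trimethylsilane; 17 5,7-bis(benzyloxy)-2-[3,4-bis(benzyloxy)phenyl]-6-iodo-4H-chromen-4-one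
Product: 20 5,7-bis(benzyloxy)-2-[3,4-bis(benzyloxy)phenyl]-6-{[(1S,2S)-2-hydroxy-2,6,6-trimethylcyclohexyl]methyl}-4H-chromen-4-one, via alkylzinc iodide 18 (not isolated), via trimethylsilyl ether 19 (not isolated)
Conditions: Zn dust (activated with 1,2-dibromoethane and TMSCl), LiCl, THF, 50 °C; then 17, Pd(OAc)2 (5 mol %), SPhos (10 mol %), THF/NMP, 60 °C; then TBAF, THF, 0 °C
Reagents that add atoms: none
Why: Negishi cross-coupling, in which zinc inserts into the primary C–I bond of 13, the alkylzinc iodide 18 transmetalates to the aryl–Pd–I complex formed by oxidative addition of zerovalent palladium into the C–I bond at flavone C-6 of 17, and the bulky biaryl phosphine SPhos should let reductive elimination between the two ortho benzyloxy groups outrun β-hydride elimination; no stereocenter takes part, and fluoride then cleaves the trimethylsilyl ether.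

Step 15
Reactants: 20 5,7-bis(benzyloxy)-2-[3,4-bis(benzyloxy)phenyl]-6-{[(1S,2S)-2-hydroxy-2,6,6-trimethylcyclohexyl]methyl}-4H-chromen-4-one
Product: 21 2-(3,4-dihydroxyphenyl)-5,7-dihydroxy-6-{[(1S,2S)-2-hydroxy-2,6,6-trimethylcyclohexyl]methyl}-4H-chromen-4-one (CNP0257603.1)
Conditions: H2 (1 atm), Pd/C (10 %), EtOAc/MeOH, rt
Reagents that add atoms: none
Why: Hydrogenolysis of the four benzyl aryl ethers over Pd/C at 1 atm and room temperature should leave the chromone C2=C3 bond and the tertiary alcohol intact, the reaction being stopped once four equivalents of hydrogen are taken up.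

Compound list
1 | 2,6-dimethylbenzoic acid | Cc1cccc(C)c1C(=O)O | starting material
2 | 2,6-dimethylcyclohexa-2,5-diene-1-carboxylic acid | CC1=CCC=C(C)C1C(=O)O | intermediate
3 | (2,6-dimethylcyclohexa-2,5-dien-1-yl)methanol | CC1=CCC=C(C)C1CO | intermediate
4 | diiodomethane | ICI | starting material
5 | iodomethylzinc alkoxide of 3 | IC[Zn]OCC1C(C)=CCC=C1C | intermediate (not isolated)
6 | [(1S,2R,6R)-1,3-dimethylbicyclo[4.1.0]hept-3-en-2-yl]methanol (cyclopropane CH2 cis to the CH2OH arm) | C[C@]12C[C@H]1CC=C(C)[C@H]2CO | intermediate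
7 | tert-butyl{[(1S,2R,6R)-1,3-dimethylbicyclo[4.1.0]hept-3-en-2-yl]methoxy}dimethylsilane | C[C@]12C[C@H]1CC=C(C)[C@H]2CO[Si](C)(C)C(C)(C)C | intermediate
8 | anti-epoxide of 7 (oxirane oxygen trans to the cyclopropane CH2 and to the CH2OTBS arm) | C[C@]12C[C@H]1C[C@@H]3O[C@]3(C)[C@H]2CO[Si](C)(C)C(C)(C)C | intermediate
9 | (1S,2R,3S,6R)-2-{[(tert-butyldimethylsilyl)oxy]methyl}-1,3-dimethylbicyclo[4.1.0]heptan-3-ol (hydroxyl trans to the arm) | C[C@]12C[C@H]1CC[C@](C)(O)[C@H]2CO[Si](C)(C)C(C)(C)C | intermediate
10 | (1S,2R)-2-{[(tert-butyldimethylsilyl)oxy]methyl}-1,3,3-trimethylcyclohexan-1-ol | CC1(C)CCC[C@](C)(O)[C@H]1CO[Si](C)(C)C(C)(C)C | intermediate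
11 | (1S,2R)-2-(hydroxymethyl)-1,3,3-trimethylcyclohexan-1-ol | CC1(C)CCC[C@](C)(O)[C@H]1CO | intermediate
12 | (1S,2S)-2-(iodomethyl)-1,3,3-trimethylcyclohexan-1-ol | CC1(C)CCC[C@](C)(O)[C@H]1CI | intermediate
13 | {[(1S,2S)-2-(iodomethyl)-1,3,3-trimethylcyclohexyl]oxy}trimethylsilane | CC1(C)CCC[C@](C)(O[Si](C)(C)C)[C@H]1CI | intermediate
14 | luteolin | O=c1cc(-c2ccc(O)c(O)c2)oc2cc(O)cc(O)c12 | starting material
15 | 7-(benzyloxy)-2-[3,4-bis(benzyloxy)phenyl]-5-hydroxy-4H-chromen-4-one | O=c1cc(-c2ccc(OCc3ccccc3)c(OCc3ccccc3)c2)oc2cc(OCc3ccccc3)cc(O)c12 | intermediate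
16 | 7-(benzyloxy)-2-[3,4-bis(benzyloxy)phenyl]-5-hydroxy-6-iodo-4H-chromen-4-one | O=c1cc(-c2ccc(OCc3ccccc3)c(OCc3ccccc3)c2)oc2cc(OCc3ccccc3)c(I)c(O)c12 | intermediate
17 | 5,7-bis(benzyloxy)-2-[3,4-bis(benzyloxy)phenyl]-6-iodo-4H-chromen-4-one | O=c1cc(-c2ccc(OCc3ccccc3)c(OCc3ccccc3)c2)oc2cc(OCc3ccccc3)c(I)c(OCc3ccccc3)c12 | intermediate
18 | alkylzinc iodide from 13, {[(1S,2S)-2,6,6-trimethyl-2-(trimethylsilyloxy)cyclohexyl]methyl}zinc iodide | CC1(C)CCC[C@](C)(O[Si](C)(C)C)[C@H]1C[Zn]I | intermediate (not isolated)
19 | trimethylsilyl ether of 20, 5,7-bis(benzyloxy)-2-[3,4-bis(benzyloxy)phenyl]-6-{[(1S,2S)-2,6,6-trimethyl-2-(trimethylsilyloxy)cyclohexyl]methyl}-4H-chromen-4-one | CC1(C)CCC[C@](C)(O[Si](C)(C)C)[C@H]1Cc1c(OCc2ccccc2)cc2oc(-c3ccc(OCc4ccccc4)c(OCc4ccccc4)c3)cc(=O)c2c1OCc1ccccc1 | intermediate (not isolated)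
20 | 5,7-bis(benzyloxy)-2-[3,4-bis(benzyloxy)phenyl]-6-{[(1S,2S)-2-hydroxy-2,6,6-trimethylcyclohexyl]methyl}-4H-chromen-4-one | CC1(C)CCC[C@](C)(O)[C@H]1Cc1c(OCc2ccccc2)cc2oc(-c3ccc(OCc4ccccc4)c(OCc4ccccc4)c3)cc(=O)c2c1OCc1ccccc1 | intermediate
21 | 2-(3,4-dihydroxyphenyl)-5,7-dihydroxy-6-{[(1S,2S)-2-hydroxy-2,6,6-trimethylcyclohexyl]methyl}-4H-chromen-4-one | CC1(C)CCC[C@](C)(O)[C@H]1Cc1c(O)cc2oc(-c3ccc(O)c(O)c3)cc(=O)c2c1O | target

Total step count: 15 (steps 1–10 for the cyclohexyl fragment, steps 11–13 for the flavone fragment, steps 14 and 15 after convergence).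
Longest linear sequence: 12 steps (steps 1–10, 14 and 15, from 1 to 21).

Steps most likely to fail

1. Step 3 (the step proposed as a new method). What may go wrong is weak discrimination between the two enantiotopic alkenes by the boronate-bound carbenoid, giving low enantiomeric purity, together with over-cyclopropanation to the bis-adduct. The fallback uses known chemistry only, sets out from 3 and returns at 6. An achiral hydroxyl-directed Simmons–Smith cyclopropanation of 3 (Et2Zn, CH2I2, CH2Cl2, 0 °C, limited reagent) should give racemic cis-(1,3-dimethylbicyclo[4.1.0]hept-3-en-2-yl)methanol F1. Esterification with (S)-2-methoxy-2-phenylacetic acid (DCC, DMAP, CH2Cl2) converts it into two diastereomers, the (S)-O-methylmandelate of 6 F2 and the (S)-O-methylmandelate of ent-6 F3, which are separated by chromatography or crystallisation. Saponification of F2 (LiOH, THF/H2O) returns 6 as a single enantiomer, at the cost of half the material.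

2. Step 14. What may go wrong is slow transmetalation between the β-branched alkylzinc and the doubly ortho-substituted aryl–palladium complex, so that β-hydride elimination and reduction of the aryl iodide take over. The fallback sets out from 13 and returns at 19. Iodine–lithium exchange (t-BuLi, 2 equiv, Et2O, −78 °C) gives the alkyllithium from 13 F4, which is trapped with 9-methoxy-9-borabicyclo[3.3.1]nonane as the lithium B-alkyl-B-methoxy-9-BBN borinate F5. A B-alkyl Suzuki–Miyaura coupling of this more nucleophilic ate complex with 17 (PdCl2(dppf), aq. K3PO4, DMF, rt to 50 °C) should give 19, which is desilylated with TBAF to 20 as in step 14.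

3. Step 9. What may go wrong is participation of the neighbouring tertiary hydroxyl at the activated phosphonium stage (cyclic ether formation or dehydration) while SN2 displacement at the β-branched carbon is slow. The fallback sets out from 11 and returns at 12. Selective sulfonylation of the primary hydroxyl (TsCl, pyridine, 0 °C) gives [(1R,2S)-2-hydroxy-2,6,6-trimethylcyclohexyl]methyl 4-methylbenzenesulfonate F6, an isolable sulfonate that needs no phosphorus activation. Finkelstein displacement (NaI, butanone, reflux) then gives 12.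

Further compounds
F1 | step 3 | racemic cis-(1,3-dimethylbicyclo[4.1.0]hept-3-en-2-yl)methanol | C[C@]12C[C@H]1CC=C(C)[C@H]2CO.C[C@@]12C[C@@H]1CC=C(C)[C@@H]2CO
F2 | step 3 | (S)-O-methylmandelate of 6 | C[C@]12C[C@H]1CC=C(C)[C@H]2COC(=O)[C@@H](OC)c1ccccc1
F3 | step 3 | (S)-O-methylmandelate of ent-6 | C[C@@]12C[C@@H]1CC=C(C)[C@@H]2COC(=O)[C@@H](OC)c1ccccc1
F4 | step 14 | alkyllithium from 13 | CC1(C)CCC[C@](C)(O[Si](C)(C)C)[C@H]1C[Li]
F5 | step 14 | lithium B-alkyl-B-methoxy-9-BBN borinate | CC1(C)CCC[C@](C)(O[Si](C)(C)C)[C@H]1C[B-]1(OC)C2CCCC1CCC2.[Li+]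
F6 | step 9 | [(1R,2S)-2-hydroxy-2,6,6-trimethylcyclohexyl]methyl 4-methylbenzenesulfonate | CC1(C)CCC[C@](C)(O)[C@H]1COS(=O)(=O)c1ccc(C)cc1
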